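**Proposal: synthesis of (R)-8-[1-(4-hydroxy-3,5-dimethoxyphenyl)ethyl]-3,5,7-trihydroxy-2-(4-hydroxy-3-methoxyphenyl)-4H-chromen-4-one (23) by enantioselective methylation of a syringyl para-quinone methide**

## The problem

The target 23 is a flavonol: a 3-hydroxy-4H-chromen-4-one (rings A and C) with a 4-hydroxy-3-methoxyphenyl ring B at C2, free hydroxyls at C3, C5 and C7, and a 1-(4-hydroxy-3,5-dimethoxyphenyl)ethyl group at C8 of ring A. Ring A is a phloroglucinol with two carbon substituents, the C4 carbonyl at C4a and the benzylic carbon Cα at C8, both ortho to the oxygen that becomes O1. That oxygen must be told apart from the C5 and C7 oxygens and both carbons placed unambiguously, or the 6-substituted isomer results. Cα is the only stereocentre (R, a 1,1-diarylethane methine). The rest of the molecule is flat and offers nothing that could control it, so its configuration has to come from a reagent or catalyst and must then survive every later step. Three methyl ethers must remain while five phenols are unveiled, which rules out methyl-ether protection of the phenols. The electron-rich rings are prone to oxidation. The Cα–ring A bond can be broken by ipso-protonation under strong acid. Whenever the syringyl hydroxyl is free, oxidation to a quinone methide would erase the stereocentre. The enabling feature is that this hydroxyl sits para to Cα: removing the methyl group from Cα leaves a para-quinone methide whose exocyclic carbon is Cα. Because the quinone ring carries the same methoxy group on both sides, it has no E/Z isomers and offers one prochiral carbon to an enantioselective methyl transfer.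

## Retrosynthesis

**23 from 22.** The four benzyl–oxygen bonds (O5, O7, O4' and the syringyl oxygen) are cut last. Benzyl ethers are chosen over any acid- or Lewis-acid-labile group because one neutral hydrogenolysis removes them all. It leaves the three methoxy groups, the flavonol double bond and the Cα–aryl bonds alone. The forward step only has to stop before the chromenone is reduced.

**22 from 20, and 20 from 18 and 19.** Ring C is opened at O1–C2 and the C3–OH bond is removed, giving the 2'-hydroxychalcone 20. Its Cα=Cβ bond is then cut to the acetophenone 18 and O-benzylvanillin 19. An oxidative chalcone cyclisation gives the C3 hydroxyl directly, whereas a flavone-forming closure would need a separate C3 oxidation next to two very electron-rich rings. 18 and 19 are far simpler than 22, and 19 is purchasable. The forward cyclisation must close six-membered (flavonol) and not five-membered (aurone).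

**18 from 17, and 17 from 14.** The MOM ether on the future O1 is cut, then the C4a–acetyl bond, leading to the aryl bromide 14. A Friedel–Crafts or Fries acetylation of a bromine-free phenol was the neighbouring option. It is rejected because ring A would offer two open positions and the Lewis acid would threaten both the benzyl ethers and the Cα–ring A bond. A bromine atom placed early fixes the position, and bromine–lithium exchange installs the acetyl group under basic, cold conditions. The forward step needs exchange to be faster than any deprotonation and needs the acylation to stop at the ketone.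

**14 from 13, and 13 from 10 and 11.** The benzyl ether of the syringyl phenol is cut, then the Cα–CH3 bond, giving the para-quinone methide 10 and dimethylzinc 11. This is the only cut that creates the stereocentre and the methyl group in one event, with no later redox or deoxygenation. The alternative cut at Cα–aryl would require an enantioselective arylation between two similar, hindered arenes. 10 is achiral and has no geometric isomers. The forward step needs 1,6-regioselectivity, face selectivity from a chiral copper catalyst, and tolerance of the aryl bromide.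

**10 from 9, and 9 from 4 and 6.** The quinone methide is traced to the benzylic acetate 9 (1,6-elimination after fluoride cleaves the silyl ether). The Cα–syringyl bond of 9 is cut to the aldehyde 4 and the aryl bromide 6, used as its Grignard reagent 7. The opposite polarity (metalated ring A plus a syringaldehyde) would require metalating ring A beside its bromine. The forward addition must touch only the formyl group, which is why a Grignard reagent and not an aryllithium is planned. The alkoxide 8 is acetylated in the same flask to provide the leaving group.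

**4 from 3, 2 and 1; 6 from 5.** The MOM ether, the C–Br bond and the formyl C–C bond are cut in turn, leading to 3,5-bis(benzyloxy)phenol 1. 6 is the silyl ether of 4-bromo-2,6-dimethoxyphenol 5. The formylation must go ortho to the hydroxyl, so a magnesium-mediated method is preferred to a Vilsmeier reaction, which tends to attack para in 3,5-dialkoxyphenols. The hydroxyl left beside the formyl group in 2 is the oxygen that becomes O1. It directs the bromination to its free ortho position (3) and is then marked with MOM (4).

## Roads not taken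

**Alternative 1:** carbonylative assembly of ring C. The cut removes C4a–C4, C4–C3 and O1–C2 at once. In the forward step the ortho-iodophenol A2, carbon monoxide and the ring B alkyne A3 are joined by PdCl2(PPh3)2 and diethylamine to give the flavone A1. Its merits are real: three components in one step, ring B introduced as a simple alkyne, and the C4 carbon taken from CO, so no acetyl group has to be installed. In ring C construction it is shorter than the chosen plan, which spends four steps (9 to 12) on the same ring. Its weak points for this target are three. A1 is a flavone, so the C3 hydroxyl must be added afterwards by an oxidation next to two electron-rich rings and a tertiary, doubly benzylic C–H. Five-membered closure to an aurone competes in this annulation. And A2 already contains the stereocentre, so this plan has no answer of its own to the stereochemical question and needs a regioselective iodination of ring A as well. The chosen plan sets against the shorter ring C assembly a flavonol at the right oxidation level and a built-in solution for Cα.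

**Alternative 2:** benzannulation to a differentiated ring A. The cut removes C8–C8a and C6–C7. Heating the cyclobutenone A5 with the enantiopure silyl ynol ether A6 should give the phenol A4 through a vinylketene, [2+2] cycloaddition, four-electron ring opening and six-electron electrocyclisation. Its strength is one the chosen plan lacks: the three ring A oxygens emerge fully differentiated (free hydroxyl, silyl ether, benzyl ether) with the side chain placed regiospecifically and without a transition metal. The chosen route reaches that differentiation only through a MOM group and a regioselective bromination. Against it, the stereocentre must already exist in A6 as a propargylic, benzylic methine. It needs its own asymmetric synthesis and is exposed to strong base during ynol ether formation and to heat during the annulation. A6 is itself a multistep target. A4 still lacks the C4a acyl carbon, so an ortho-acylation of an electron-rich phenol returns. Overall the route is longer and moves the stereochemical problem elsewhere.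

**Alternative 3:** enzymatic dynamic kinetic resolution. The cut is a C–H bond at the future methyl carbon. The lactol A8 racemises through its ring-opened aldehyde tautomer, and a ketoreductase with NADPH reduces one enantiomer of that aldehyde to the alcohol A7. In principle all material is converted, the selectivity of an enzyme may exceed that of the copper catalyst, and no quinone methide or organometallic reagent is handled. In these respects it is the better road. Its weak points are the substrate and the aftermath. The enzyme must distinguish two large aryl groups on the α-carbon of a poorly water-soluble, tribenzylated compound, which calls for enzyme screening. The CH2OH group of A7 must then be deoxygenated to CH3 over two or three steps. Activating that alcohol beside a free ortho-phenol invites closure to a dihydrobenzofuran, so extra protection is needed, and ring A must still be acylated. The chosen plan forms the C–CH3 bond and the stereocentre together with no redox corrections.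

Key step: step 7

## Route

Assumption: compounds 1, 5, 11 and 19 are taken as purchasable. The sense of induction of the phosphoramidite in step 7 cannot be assigned in advance for this substrate. The (S,R,R) ligand is written, and its (R,S,S) antipode is used instead if that is the one leading to the R product.

Step 1
Reactants: 1 3,5-bis(benzyloxy)phenol
Product: 2 4,6-bis(benzyloxy)-2-hydroxybenzaldehyde
Conditions: MgCl2, Et3N, (CH2O)n, MeCN, reflux; then 1 M HCl
Reagents that add atoms: paraformaldehyde (as formaldehyde), C=O
Why: Magnesium-mediated ortho-formylation of a phenol (Casnati–Skattebøl type): the magnesium phenoxide delivers formaldehyde to the ortho position only and a second formaldehyde accepts hydride, so the aldehyde level is reached in one pot. The two ortho positions of 1 are equivalent, so one product is expected.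

Step 2
Reactants: 2 4,6-bis(benzyloxy)-2-hydroxybenzaldehyde
Product: 3 4,6-bis(benzyloxy)-3-bromo-2-hydroxybenzaldehyde
Conditions: NBS (1.0 equiv), CH2Cl2, −20 to 0 °C
Reagents that add atoms: N-bromosuccinimide, O=C1CCC(=O)N1Br
Why: Electrophilic aromatic bromination. C3 lies between the chelated hydroxyl and one benzyloxy group while C5 is buttressed by two benzyloxy groups, and substitution ortho to the hydrogen-bonded hydroxyl is the usual course for 2-hydroxy-4,6-dialkoxyaryl carbonyl compounds. One equivalent at low temperature limits dibromination.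

Step 3
Reactants: 3 4,6-bis(benzyloxy)-3-bromo-2-hydroxybenzaldehyde
Product: 4 4,6-bis(benzyloxy)-3-bromo-2-(methoxymethoxy)benzaldehyde
Conditions: MOMCl, K2CO3, DMF, 0 °C to rt
Reagents that add atoms: chloromethyl methyl ether, COCCl
Why: Williamson-type O-alkylation of an acidic, chelated phenol. The small, reactive chloromethyl ether reaches the hindered oxygen, and the MOM group marks the oxygen that later becomes O1.

Step 4
Reactants: 5 4-bromo-2,6-dimethoxyphenol
Product: 6 (4-bromo-2,6-dimethoxyphenoxy)(tert-butyl)dimethylsilane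
Conditions: TBSCl, imidazole, DMF, rt to 40 °C
Reagents that add atoms: tert-butyldimethylsilyl chloride, CC(C)(C)[Si](C)(C)Cl
Why: Standard imidazole-promoted silylation of a phenol. The silyl ether masks the acidic proton for the Grignard step and later serves as the fluoride-sensitive trigger.

Step 5
Reactants: 6 (4-bromo-2,6-dimethoxyphenoxy)(tert-butyl)dimethylsilane; 4 4,6-bis(benzyloxy)-3-bromo-2-(methoxymethoxy)benzaldehyde
Product: 9 [4,6-bis(benzyloxy)-3-bromo-2-(methoxymethoxy)phenyl]{4-[(tert-butyldimethylsilyl)oxy]-3,5-dimethoxyphenyl}methyl acetate (racemic), via aryl Grignard reagent 7 (not isolated), via bromomagnesium alkoxide 8 (not isolated)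
Conditions: 6, Mg (I2 cat.), THF, 50 °C; then 4, THF, −20 to 0 °C; then Ac2O, DMAP (cat.), 0 °C to rt
Reagents that add atoms: acetic anhydride, CC(=O)OC(C)=O; magnesium, [Mg] (held only in 7 and 8)
Why: Grignard addition to an aldehyde followed by O-acylation of the alkoxide in the same flask. An arylmagnesium bromide adds to the formyl group without exchanging with the ring A bromide, and the acetate supplies the leaving group for the next step.

Step 6
Reactants: 9 [4,6-bis(benzyloxy)-3-bromo-2-(methoxymethoxy)phenyl]{4-[(tert-butyldimethylsilyl)oxy]-3,5-dimethoxyphenyl}methyl acetate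
Product: 10 4-{[4,6-bis(benzyloxy)-3-bromo-2-(methoxymethoxy)phenyl]methylidene}-2,6-dimethoxycyclohexa-2,5-dien-1-one
Conditions: Bu4NF (1.05 equiv), 4 Å MS, THF, −40 to 0 °C; used at once
Reagents that add atoms: none
Why: Fluoride-triggered 1,6-elimination: cleavage of the Si–O bond frees a phenoxide that expels the para-benzylic acetate, the established way to generate para-quinone methides. The electron-rich ring A on Cα and the two methoxy groups should make 10 persistent enough to be transferred directly to step 7.

Step 7
Reactants: 10 4-{[4,6-bis(benzyloxy)-3-bromo-2-(methoxymethoxy)phenyl]methylidene}-2,6-dimethoxycyclohexa-2,5-dien-1-one; 11 dimethylzinc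
Product: 13 4-{(1R)-1-[4,6-bis(benzyloxy)-3-bromo-2-(methoxymethoxy)phenyl]ethyl}-2,6-dimethoxyphenol, via methylzinc phenoxide 12 (not isolated)
Conditions: Cu(OTf)2 (5 mol%), (S,R,R)-binaphthol-derived N,N-bis(1-phenylethyl)phosphoramidite (10 mol%), ZnMe2 (3 equiv), toluene, −20 °C to rt; then 1 M HCl, 0 °C
Reagents that add atoms: dimethylzinc (11), C[Zn]C
Why: ZnMe2 reduces divalent copper to monovalent copper and transmetalates to a phosphoramidite-bound methylcopper species, which binds the exocyclic C=C bond of 10 while zinc activates the quinone carbonyl; oxidative addition at Cα gives a σ-bonded trivalent copper intermediate and reductive elimination forms the Cα–CH3 bond, the ring aromatising to the methylzinc phenoxide 12, which makes the addition irreversible. The closest known reaction type is the copper/phosphoramidite-catalysed enantioselective 1,6-conjugate addition of dialkylzinc reagents to para-quinone methides, itself an outgrowth of the 1,4-addition to enones; methyl transfer and the 2,6-dimethoxy quinone ring are the only extensions. No ring is closed. The single new stereocentre is under catalyst control: the chiral ligand on copper differentiates the two faces of the prochiral exocyclic carbon by distinguishing the bulky, doubly ortho-substituted ring A from the vinylic hydrogen. Because the quinone ring is symmetric, the substrate is a single geometric isomer, so one substrate geometry meets one catalyst. The step needs 1,6- over 1,2-addition, secured by the two methoxy groups flanking the carbonyl and the soft organocopper nucleophile; it needs the aryl bromide to stay intact, secured because methylcopper does not insert into an electron-rich, hindered C–Br bond at these temperatures; and it needs a negligible uncatalysed background, secured by the low nucleophilicity of ZnMe2 alone. Mild acidic work-up protonates 12 to give 13.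

Step 8
Reactants: 13 4-{(1R)-1-[4,6-bis(benzyloxy)-3-bromo-2-(methoxymethoxy)phenyl]ethyl}-2,6-dimethoxyphenol
Product: 14 2-(benzyloxy)-5-{(1R)-1-[4,6-bis(benzyloxy)-3-bromo-2-(methoxymethoxy)phenyl]ethyl}-1,3-dimethoxybenzene
Conditions: BnBr, K2CO3, DMF, rt, argon
Reagents that add atoms: benzyl bromide, BrCc1ccccc1
Why: Williamson ether synthesis on the hindered syringyl phenol. Capping this hydroxyl closes the oxidative path back to a quinone methide, so the stereocentre is safe in the base and peroxide steps that follow.

Step 9
Reactants: 14 2-(benzyloxy)-5-{(1R)-1-[4,6-bis(benzyloxy)-3-bromo-2-(methoxymethoxy)phenyl]ethyl}-1,3-dimethoxybenzene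
Product: 17 1-[4,6-bis(benzyloxy)-3-{(1R)-1-[4-(benzyloxy)-3,5-dimethoxyphenyl]ethyl}-2-(methoxymethoxy)phenyl]ethan-1-one, via aryllithium 15 (not isolated), via lithium hemiaminal adduct 16 (not isolated)
Conditions: n-BuLi (1.1 equiv), THF, −78 °C; then MeC(O)N(OMe)Me, −78 to 0 °C; then H2O
Reagents that add atoms: N-methoxy-N-methylacetamide, CC(=O)N(C)OC; n-butyllithium, [Li]CCCC (lithium held only in 15 and 16)
Why: Bromine–lithium exchange followed by Weinreb ketone synthesis. Exchange at −78 °C is far faster than deprotonation of the Cα–H or of the benzyl ethers, so the stereocentre is untouched, and the chelated adduct 16 releases the ketone only on work-up, so no over-addition occurs.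

Step 10
Reactants: 17 1-[4,6-bis(benzyloxy)-3-{(1R)-1-[4-(benzyloxy)-3,5-dimethoxyphenyl]ethyl}-2-(methoxymethoxy)phenyl]ethan-1-one
Product: 18 1-[4,6-bis(benzyloxy)-3-{(1R)-1-[4-(benzyloxy)-3,5-dimethoxyphenyl]ethyl}-2-hydroxyphenyl]ethan-1-one
Conditions: 2 M aq. HCl, MeOH–THF, 45 °C
Reagents that add atoms: none
Why: Acid-catalysed acetal exchange removes the MOM group, helped by formation of the chelated ortho-hydroxy ketone. With the acetyl group now deactivating ring A, dilute acid should not protonate the ring at C3 and break the Cα–aryl bond, and benzyl ethers are stable.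

Step 11
Reactants: 18 1-[4,6-bis(benzyloxy)-3-{(1R)-1-[4-(benzyloxy)-3,5-dimethoxyphenyl]ethyl}-2-hydroxyphenyl]ethan-1-one; 19 4-(benzyloxy)-3-methoxybenzaldehyde
Product: 20 (2E)-1-[4,6-bis(benzyloxy)-3-{(1R)-1-[4-(benzyloxy)-3,5-dimethoxyphenyl]ethyl}-2-hydroxyphenyl]-3-[4-(benzyloxy)-3-methoxyphenyl]prop-2-en-1-one
Conditions: 50% aq. KOH, EtOH–THF, rt
Reagents that add atoms: none
Why: Claisen–Schmidt condensation of a 2-hydroxyacetophenone with a non-enolisable aryl aldehyde. Dehydration gives the conjugated E-enone, and the Cα–H is not acidic enough to be touched by hydroxide.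

Step 12
Reactants: 20 (2E)-1-[4,6-bis(benzyloxy)-3-{(1R)-1-[4-(benzyloxy)-3,5-dimethoxyphenyl]ethyl}-2-hydroxyphenyl]-3-[4-(benzyloxy)-3-methoxyphenyl]prop-2-en-1-one
Product: 22 5,7-bis(benzyloxy)-2-[4-(benzyloxy)-3-methoxyphenyl]-8-{(1R)-1-[4-(benzyloxy)-3,5-dimethoxyphenyl]ethyl}-3-hydroxy-4H-chromen-4-one, via trans-dihydroflavonol 21 (not isolated)
Conditions: 30% aq. H2O2, 2 M aq. NaOH, MeOH–THF, 0 °C to rt; then dilute HCl
Reagents that add atoms: hydrogen peroxide, OO
Why: Algar–Flynn–Oyamada oxidation: the phenoxide closes onto the β-carbon as alkaline peroxide oxygenates the α-carbon, and the resulting dihydroflavonol 21 is dehydrogenated in the same medium. All other phenols are benzylated, so only the 2'-phenoxide takes part.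

Step 13
Reactants: 22 5,7-bis(benzyloxy)-2-[4-(benzyloxy)-3-methoxyphenyl]-8-{(1R)-1-[4-(benzyloxy)-3,5-dimethoxyphenyl]ethyl}-3-hydroxy-4H-chromen-4-one
Product: 23 3,5,7-trihydroxy-2-(4-hydroxy-3-methoxyphenyl)-8-[(1R)-1-(4-hydroxy-3,5-dimethoxyphenyl)ethyl]-4H-chromen-4-one
Conditions: H2 (1 atm), Pd/C (10 wt% Pd), EtOAc–MeOH, rt
Reagents that add atoms: none
Why: Catalytic hydrogenolysis of four aryl benzyl ethers under neutral conditions. Methyl ethers, the flavonol double bond and the Cα–aryl bonds are not cleaved, and the absence of acid, base and oxidant protects the stereocentre beside the freed syringyl phenol.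

## Compound list

1 | 3,5-bis(benzyloxy)phenol | Oc1cc(OCc2ccccc2)cc(OCc2ccccc2)c1 | starting material
2 | 4,6-bis(benzyloxy)-2-hydroxybenzaldehyde | O=Cc1c(O)cc(OCc2ccccc2)cc1OCc1ccccc1 | intermediate
3 | 4,6-bis(benzyloxy)-3-bromo-2-hydroxybenzaldehyde | O=Cc1c(O)c(Br)c(OCc2ccccc2)cc1OCc1ccccc1 | intermediate
4 | 4,6-bis(benzyloxy)-3-bromo-2-(methoxymethoxy)benzaldehyde | O=Cc1c(OCOC)c(Br)c(OCc2ccccc2)cc1OCc1ccccc1 | intermediate
5 | 4-bromo-2,6-dimethoxyphenol | COc1cc(Br)cc(OC)c1O | starting material
6 | (4-bromo-2,6-dimethoxyphenoxy)(tert-butyl)dimethylsilane | COc1cc(Br)cc(OC)c1O[Si](C)(C)C(C)(C)C | intermediate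
7 | {4-[(tert-butyldimethylsilyl)oxy]-3,5-dimethoxyphenyl}magnesium bromide | COc1cc([Mg]Br)cc(OC)c1O[Si](C)(C)C(C)(C)C | intermediate (not isolated)
8 | bromomagnesium [4,6-bis(benzyloxy)-3-bromo-2-(methoxymethoxy)phenyl]{4-[(tert-butyldimethylsilyl)oxy]-3,5-dimethoxyphenyl}methanolate (racemic) | COc1cc(C(O[Mg]Br)c2c(OCOC)c(Br)c(OCc3ccccc3)cc2OCc2ccccc2)cc(OC)c1O[Si](C)(C)C(C)(C)C | intermediate (not isolated)
9 | [4,6-bis(benzyloxy)-3-bromo-2-(methoxymethoxy)phenyl]{4-[(tert-butyldimethylsilyl)oxy]-3,5-dimethoxyphenyl}methyl acetate (racemic) | COc1cc(C(OC(C)=O)c2c(OCOC)c(Br)c(OCc3ccccc3)cc2OCc2ccccc2)cc(OC)c1O[Si](C)(C)C(C)(C)C | intermediate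
10 | 4-{[4,6-bis(benzyloxy)-3-bromo-2-(methoxymethoxy)phenyl]methylidene}-2,6-dimethoxycyclohexa-2,5-dien-1-one | COC1=CC(=Cc2c(OCOC)c(Br)c(OCc3ccccc3)cc2OCc2ccccc2)C=C(OC)C1=O | intermediate
11 | dimethylzinc | C[Zn]C | starting material
12 | methylzinc 4-{(1R)-1-[4,6-bis(benzyloxy)-3-bromo-2-(methoxymethoxy)phenyl]ethyl}-2,6-dimethoxyphenolate | COCOc1c(Br)c(OCc2ccccc2)cc(OCc2ccccc2)c1[C@H](C)c1cc(OC)c(O[Zn]C)c(OC)c1 | intermediate (not isolated)
13 | 4-{(1R)-1-[4,6-bis(benzyloxy)-3-bromo-2-(methoxymethoxy)phenyl]ethyl}-2,6-dimethoxyphenol | COCOc1c(Br)c(OCc2ccccc2)cc(OCc2ccccc2)c1[C@H](C)c1cc(OC)c(O)c(OC)c1 | intermediate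
14 | 2-(benzyloxy)-5-{(1R)-1-[4,6-bis(benzyloxy)-3-bromo-2-(methoxymethoxy)phenyl]ethyl}-1,3-dimethoxybenzene | COCOc1c(Br)c(OCc2ccccc2)cc(OCc2ccccc2)c1[C@H](C)c1cc(OC)c(OCc2ccccc2)c(OC)c1 | intermediate
15 | [2,4-bis(benzyloxy)-5-{(1R)-1-[4-(benzyloxy)-3,5-dimethoxyphenyl]ethyl}-6-(methoxymethoxy)phenyl]lithium | COCOc1c([Li])c(OCc2ccccc2)cc(OCc2ccccc2)c1[C@H](C)c1cc(OC)c(OCc2ccccc2)c(OC)c1 | intermediate (not isolated)
16 | lithium 1-[4,6-bis(benzyloxy)-3-{(1R)-1-[4-(benzyloxy)-3,5-dimethoxyphenyl]ethyl}-2-(methoxymethoxy)phenyl]-1-[methoxy(methyl)amino]ethan-1-olate (both epimers at the new carbon) | COCOc1c(C(C)(O[Li])N(C)OC)c(OCc2ccccc2)cc(OCc2ccccc2)c1[C@H](C)c1cc(OC)c(OCc2ccccc2)c(OC)c1 | intermediate (not isolated)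
17 | 1-[4,6-bis(benzyloxy)-3-{(1R)-1-[4-(benzyloxy)-3,5-dimethoxyphenyl]ethyl}-2-(methoxymethoxy)phenyl]ethan-1-one | COCOc1c(C(C)=O)c(OCc2ccccc2)cc(OCc2ccccc2)c1[C@H](C)c1cc(OC)c(OCc2ccccc2)c(OC)c1 | intermediate
18 | 1-[4,6-bis(benzyloxy)-3-{(1R)-1-[4-(benzyloxy)-3,5-dimethoxyphenyl]ethyl}-2-hydroxyphenyl]ethan-1-one | CC(=O)c1c(O)c([C@H](C)c2cc(OC)c(OCc3ccccc3)c(OC)c2)c(OCc2ccccc2)cc1OCc1ccccc1 | intermediate
19 | 4-(benzyloxy)-3-methoxybenzaldehyde | COc1cc(C=O)ccc1OCc1ccccc1 | starting material
20 | (2E)-1-[4,6-bis(benzyloxy)-3-{(1R)-1-[4-(benzyloxy)-3,5-dimethoxyphenyl]ethyl}-2-hydroxyphenyl]-3-[4-(benzyloxy)-3-methoxyphenyl]prop-2-en-1-one | COc1cc(/C=C/C(=O)c2c(O)c([C@H](C)c3cc(OC)c(OCc4ccccc4)c(OC)c3)c(OCc3ccccc3)cc2OCc2ccccc2)ccc1OCc1ccccc1 | intermediate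
21 | 5,7-bis(benzyloxy)-2-[4-(benzyloxy)-3-methoxyphenyl]-8-{(1R)-1-[4-(benzyloxy)-3,5-dimethoxyphenyl]ethyl}-3-hydroxy-2,3-dihydro-4H-chromen-4-one (2,3-trans, both trans diastereomers) | COc1cc(C2Oc3c([C@H](C)c4cc(OC)c(OCc5ccccc5)c(OC)c4)c(OCc4ccccc4)cc(OCc4ccccc4)c3C(=O)C2O)ccc1OCc1ccccc1 | intermediate (not isolated)
22 | 5,7-bis(benzyloxy)-2-[4-(benzyloxy)-3-methoxyphenyl]-8-{(1R)-1-[4-(benzyloxy)-3,5-dimethoxyphenyl]ethyl}-3-hydroxy-4H-chromen-4-one | COc1cc(-c2oc3c([C@H](C)c4cc(OC)c(OCc5ccccc5)c(OC)c4)c(OCc4ccccc4)cc(OCc4ccccc4)c3c(=O)c2O)ccc1OCc1ccccc1 | intermediate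
23 | 3,5,7-trihydroxy-2-(4-hydroxy-3-methoxyphenyl)-8-[(1R)-1-(4-hydroxy-3,5-dimethoxyphenyl)ethyl]-4H-chromen-4-one | COc1cc(-c2oc3c([C@H](C)c4cc(OC)c(O)c(OC)c4)c(O)cc(O)c3c(=O)c2O)ccc1O | target

## Step count and least certain steps

Total: 13 steps. Longest linear sequence: 12 steps (1 to 23 through steps 1, 2, 3, 5 to 13); step 4 is a one-step side branch.

**Step 7 (key step).** The most likely failure is slow methyl transfer. Dimethylzinc is the least reactive dialkylzinc and Cα is shielded by a doubly ortho-substituted ring, so the quinone methide may decay by hydration or self-condensation first. The second concern is poor facial discrimination at a carbon whose large substituent is twisted out of plane. The fallback sets out from 4 (with Grignard reagent 7) and returns at 13. It replaces the conjugate addition by an asymmetric alkene hydrogenation: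
- Quenching the Grignard adduct with water instead of acetic anhydride gives racemic [4,6-bis(benzyloxy)-3-bromo-2-(methoxymethoxy)phenyl]{4-[(tert-butyldimethylsilyl)oxy]-3,5-dimethoxyphenyl}methanol F1.
- MnO2 oxidation gives [4,6-bis(benzyloxy)-3-bromo-2-(methoxymethoxy)phenyl]{4-[(tert-butyldimethylsilyl)oxy]-3,5-dimethoxyphenyl}methanone F2.
- Wittig methylenation with Ph3P=CH2 gives the 1,1-diarylethene tert-butyl(4-{1-[4,6-bis(benzyloxy)-3-bromo-2-(methoxymethoxy)phenyl]ethenyl}-2,6-dimethoxyphenoxy)dimethylsilane F3.
- Iridium-catalysed asymmetric hydrogenation ([Ir(cod)(P,N)]BArF with a chiral phosphine–oxazoline ligand, H2) gives tert-butyl(4-{(1R)-1-[4,6-bis(benzyloxy)-3-bromo-2-(methoxymethoxy)phenyl]ethyl}-2,6-dimethoxyphenoxy)dimethylsilane F4. The steric contrast between the di-ortho-substituted ring A and the syringyl ring is relied on for differentiation.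
- Bu4NF then gives 13.

**Step 2.** Bromination may go in part to C5 or proceed twice, because both open positions are activated by three oxygens. The fallback sets out from 2 and returns at 4, replacing electrophilic substitution by directed metalation. MOM protection of 2 gives 2,4-bis(benzyloxy)-6-(methoxymethoxy)benzaldehyde F5. Addition of lithium 4-methylpiperazin-1-ide masks the formyl group in the flask as lithium [2,4-bis(benzyloxy)-6-(methoxymethoxy)phenyl](4-methylpiperazin-1-yl)methanolate F6. n-BuLi then metalates the position between the MOM and benzyloxy groups (MOM being the stronger director), and 1,2-dibromotetrachloroethane followed by aqueous work-up gives 4.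

**Step 6.** The quinone methide may be lost on isolation by addition of water or by self-condensation, and the acetate 9 may ionise prematurely. The fallback sets out from 9 and returns at 13. Treating 9 with Bu4NF in the presence of sodium 4-methylbenzenesulfinate and AcOH intercepts the quinone methide as it forms, giving the bench-stable racemic sulfone 4-{[4,6-bis(benzyloxy)-3-bromo-2-(methoxymethoxy)phenyl](4-methylbenzenesulfonyl)methyl}-2,6-dimethoxyphenol F7. In step 7 one further equivalent of ZnMe2 converts F7 into its zinc phenoxide, which expels sulfinate and releases 10 in the presence of the copper catalyst.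

**Step 9.** The hindered aryllithium 15 may take a proton from the α-CH of the amide instead of adding to it, giving net loss of bromine. The fallback sets out from 14 and returns at 18, replacing the organolithium by a cross-coupling. Stille coupling with tributyl(1-ethoxyvinyl)stannane (Pd(PPh3)4, CsF, dioxane, 100 °C) gives 2-(benzyloxy)-5-{(1R)-1-[4,6-bis(benzyloxy)-3-(1-ethoxyethenyl)-2-(methoxymethoxy)phenyl]ethyl}-1,3-dimethoxybenzene F8. HCl in MeOH then hydrolyses the enol ether and removes the MOM group in one operation to give 18.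

**Step 12.** Cyclisation may divert to the five-membered aurone, a known tendency of chalcones with an alkoxy group at C6', and ring B may be over-oxidised. The fallback sets out from 17 and returns at 22 by way of 21, keeping the phenol masked during the peroxide step:
- Claisen–Schmidt condensation of 17 with 19 gives (2E)-1-[4,6-bis(benzyloxy)-3-{(1R)-1-[4-(benzyloxy)-3,5-dimethoxyphenyl]ethyl}-2-(methoxymethoxy)phenyl]-3-[4-(benzyloxy)-3-methoxyphenyl]prop-2-en-1-one F9.
- Alkaline H2O2 gives the trans-epoxide [4,6-bis(benzyloxy)-3-{(1R)-1-[4-(benzyloxy)-3,5-dimethoxyphenyl]ethyl}-2-(methoxymethoxy)phenyl]{3-[4-(benzyloxy)-3-methoxyphenyl]oxiran-2-yl}methanone F10.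
- HCl in MeOH removes the MOM group and the freed phenol opens the epoxide at the benzylic carbon to give 21, now isolated.
- I2 with KOAc in AcOH dehydrogenates 21 to 22.

## Further compounds

F1 | step 7 | [4,6-bis(benzyloxy)-3-bromo-2-(methoxymethoxy)phenyl]{4-[(tert-butyldimethylsilyl)oxy]-3,5-dimethoxyphenyl}methanol (racemic) | COc1cc(C(O)c2c(OCOC)c(Br)c(OCc3ccccc3)cc2OCc2ccccc2)cc(OC)c1O[Si](C)(C)C(C)(C)C
F2 | step 7 | [4,6-bis(benzyloxy)-3-bromo-2-(methoxymethoxy)phenyl]{4-[(tert-butyldimethylsilyl)oxy]-3,5-dimethoxyphenyl}methanone | COc1cc(C(=O)c2c(OCOC)c(Br)c(OCc3ccccc3)cc2OCc2ccccc2)cc(OC)c1O[Si](C)(C)C(C)(C)C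
F3 | step 7 | tert-butyl(4-{1-[4,6-bis(benzyloxy)-3-bromo-2-(methoxymethoxy)phenyl]ethenyl}-2,6-dimethoxyphenoxy)dimethylsilane | COc1cc(C(=C)c2c(OCOC)c(Br)c(OCc3ccccc3)cc2OCc2ccccc2)cc(OC)c1O[Si](C)(C)C(C)(C)C
F4 | step 7 | tert-butyl(4-{(1R)-1-[4,6-bis(benzyloxy)-3-bromo-2-(methoxymethoxy)phenyl]ethyl}-2,6-dimethoxyphenoxy)dimethylsilane | COCOc1c(Br)c(OCc2ccccc2)cc(OCc2ccccc2)c1[C@H](C)c1cc(OC)c(O[Si](C)(C)C(C)(C)C)c(OC)c1
F5 | step 2 | 2,4-bis(benzyloxy)-6-(methoxymethoxy)benzaldehyde | O=Cc1c(OCOC)cc(OCc2ccccc2)cc1OCc1ccccc1
F6 | step 2 | lithium [2,4-bis(benzyloxy)-6-(methoxymethoxy)phenyl](4-methylpiperazin-1-yl)methanolate (racemic, formed in the flask) | [Li]OC(N1CCN(C)CC1)c1c(OCOC)cc(OCc2ccccc2)cc1OCc1ccccc1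
F7 | step 6 | 4-{[4,6-bis(benzyloxy)-3-bromo-2-(methoxymethoxy)phenyl](4-methylbenzenesulfonyl)methyl}-2,6-dimethoxyphenol (racemic) | COc1cc(C(c2c(OCOC)c(Br)c(OCc3ccccc3)cc2OCc2ccccc2)S(=O)(=O)c2ccc(C)cc2)cc(OC)c1O
F8 | step 9 | 2-(benzyloxy)-5-{(1R)-1-[4,6-bis(benzyloxy)-3-(1-ethoxyethenyl)-2-(methoxymethoxy)phenyl]ethyl}-1,3-dimethoxybenzene | COCOc1c(C(=C)OCC)c(OCc2ccccc2)cc(OCc2ccccc2)c1[C@H](C)c1cc(OC)c(OCc2ccccc2)c(OC)c1
F9 | step 12 | (2E)-1-[4,6-bis(benzyloxy)-3-{(1R)-1-[4-(benzyloxy)-3,5-dimethoxyphenyl]ethyl}-2-(methoxymethoxy)phenyl]-3-[4-(benzyloxy)-3-methoxyphenyl]prop-2-en-1-one | COCOc1c(C(=O)/C=C/c2ccc(OCc3ccccc3)c(OC)c2)c(OCc2ccccc2)cc(OCc2ccccc2)c1[C@H](C)c1cc(OC)c(OCc2ccccc2)c(OC)c1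
F10 | step 12 | [4,6-bis(benzyloxy)-3-{(1R)-1-[4-(benzyloxy)-3,5-dimethoxyphenyl]ethyl}-2-(methoxymethoxy)phenyl]{3-[4-(benzyloxy)-3-methoxyphenyl]oxiran-2-yl}methanone (trans-epoxide, both diastereomers) | COCOc1c(C(=O)C2OC2c2ccc(OCc3ccccc3)c(OC)c2)c(OCc2ccccc2)cc(OCc2ccccc2)c1[C@H](C)c1cc(OC)c(OCc2ccccc2)c(OC)c1
A1 | alternative 1 | 5,7-bis(benzyloxy)-2-[4-(benzyloxy)-3-methoxyphenyl]-8-{(1R)-1-[4-(benzyloxy)-3,5-dimethoxyphenyl]ethyl}-4H-chromen-4-one | COc1cc(-c2cc(=O)c3c(OCc4ccccc4)cc(OCc4ccccc4)c([C@H](C)c4cc(OC)c(OCc5ccccc5)c(OC)c4)c3o2)ccc1OCc1ccccc1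
A2 | alternative 1 | 3,5-bis(benzyloxy)-2-{(1R)-1-[4-(benzyloxy)-3,5-dimethoxyphenyl]ethyl}-6-iodophenol | Oc1c(I)c(OCc2ccccc2)cc(OCc2ccccc2)c1[C@H](C)c1cc(OC)c(OCc2ccccc2)c(OC)c1
A3 | alternative 1 | 1-(benzyloxy)-4-ethynyl-2-methoxybenzene | C#Cc1ccc(OCc2ccccc2)c(OC)c1
A4 | alternative 2 | 5-(benzyloxy)-2-{(1R)-1-[4-(benzyloxy)-3,5-dimethoxyphenyl]ethyl}-3-[(triisopropylsilyl)oxy]phenol | Oc1cc(OCc2ccccc2)cc(O[Si](C(C)C)(C(C)C)C(C)C)c1[C@H](C)c1cc(OC)c(OCc2ccccc2)c(OC)c1
A5 | alternative 2 | 3-(benzyloxy)cyclobut-2-en-1-one | O=C1CC(OCc2ccccc2)=C1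
A6 | alternative 2 | {[(3R)-3-[4-(benzyloxy)-3,5-dimethoxyphenyl]but-1-yn-1-yl]oxy}tri(propan-2-yl)silane | CC(C)[Si](OC#C[C@H](C)c1cc(OC)c(OCc2ccccc2)c(OC)c1)(C(C)C)C(C)C
A7 | alternative 3 | 3,5-bis(benzyloxy)-2-{(1R)-1-[4-(benzyloxy)-3,5-dimethoxyphenyl]-2-hydroxyethyl}phenol | Oc1cc(OCc2ccccc2)cc(OCc2ccccc2)c1[C@H](CO)c1cc(OC)c(OCc2ccccc2)c(OC)c1
A8 | alternative 3 | 4,6-bis(benzyloxy)-3-[4-(benzyloxy)-3,5-dimethoxyphenyl]-2,3-dihydro-1-benzofuran-2-ol (racemising mixture of stereoisomers) | OC1Oc2cc(OCc3ccccc3)cc(OCc3ccccc3)c2C1c1cc(OC)c(OCc2ccccc2)c(OC)c1
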